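**Retrosynthetic overview**

1. The target is (13S)-15-acetoxylabd-8(17)-en-18-oic acid; the end game is C18 CH2OH → CO2H, acetylation at C15 and C8=O → C8=C17H2.
2. Ring B (C5–C6–C7–C8–C9–C10) has an sp2 C8 flanked by C7 and C9, so it is the retro-[4+2] adduct of a 2-silyloxydiene C7=C8(OSi)–C9=C10 and a C5=C6 dienophile. Bonds C6–C7 and C5–C10 form together, and the C1–C3 tether closes ring A (C1–C5, C10) in the same event.
3. Enabling feature: the 4β-methyl carbon C19 and C6 both sit on neighbours of C5 on the β face, so one sulfur atom can bridge them. The resulting 2-sulfolene ring (C4–C19–S–C6=C5) activates the dienophile, forces the carboxyl carbon C18 equatorial, and is later erased by LiAlH4/Raney Ni to leave C19H3 and C6H2.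
4. The precursor is open-chain apart from that temporary ring. It comes from B-alkyl Suzuki coupling of the (E)-enol triflate of a 3-alkylpentane-2,4-dione (C7–C10, C20; side chain and C13 from (S)-citronellol) with an allylated thiolane β-keto ester (C4 set by asymmetric allylation).
5. Ring order: temporary thiolane (purchased) → rings A and B together (step 12) → thiolane removed (steps 13 and 14).

Key step: step 12

Numbering remark: labdane numbering is used from compound 16 onward (C18 = 4α carboxyl carbon, C19 = 4β methyl, C20 = 10β methyl, C17 = exocyclic methylene carbon); in thiolanes 8–15, ring C3 = labdane C4, ring C2 = C19, ring C4 = C5, ring C5 = C6.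

Assumption: the ligand in step 6 is taken as whichever antipode delivers the (3S) ester 10.

**Route**

Step 1
Reactants: 1 (S)-citronellol
Product: 2 (3S)-3,7-dimethyloct-6-en-1-yl 2,2-dimethylpropanoate
Conditions: PivCl, pyridine, DMAP (cat.), CH2Cl2, 0 °C to rt
Reagents that add atoms: pivaloyl chloride, CC(C)(C)C(Cl)=O
Why: Acylation of the primary alcohol (nucleophilic acyl substitution) gives an ester that survives oxidants and mild bases until the hydride step; the C13 stereocentre comes from the chiral pool and is not touched.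

Step 2
Reactants: 2 (3S)-3,7-dimethyloct-6-en-1-yl 2,2-dimethylpropanoate
Product: 3 (4S)-6-[(2,2-dimethylpropanoyl)oxy]-4-methylhexanoic acid
Conditions: RuCl3·xH2O (2 mol %), NaIO4 (4 equiv), EtOAc/MeCN/H2O, rt
Reagents that add atoms: sodium periodate, [Na+].[O-]I(=O)(=O)=O
Why: Oxidative cleavage of the trisubstituted alkene by RuO4 generated in the flask should give the acid and acetone in one operation, with the remote stereocentre unaffected.

Step 3
Reactants: 3 (4S)-6-[(2,2-dimethylpropanoyl)oxy]-4-methylhexanoic acid
Product: 4 (3R)-5-iodo-3-methylpentyl 2,2-dimethylpropanoate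
Conditions: PhI(OAc)2, I2, cyclohexane, hν (tungsten lamp), reflux
Reagents that add atoms: iodine, II
Why: Hunsdiecker-type iodinative decarboxylation through the acyl hypoiodite and a primary radical shortens the chain by one carbon to the C11 electrophile; the descriptor changes to R only because iodine changes the CIP priorities.

Step 4
Reactants: 4 (3R)-5-iodo-3-methylpentyl 2,2-dimethylpropanoate; 5 pentane-2,4-dione
Product: 6 (3S)-5-acetyl-3-methyl-6-oxoheptyl 2,2-dimethylpropanoate
Conditions: K2CO3, acetone, reflux (5 in excess)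
Reagents that add atoms: none
Why: C-alkylation of the acetylacetone enolate by the primary iodide (SN2) gives the 3-alkyl-1,3-diketone that carries C7, C8, C9, C10 and C20.

Step 5
Reactants: 6 (3S)-5-acetyl-3-methyl-6-oxoheptyl 2,2-dimethylpropanoate
Product: 7 (3S,5E)-5-acetyl-3-methyl-6-{[(trifluoromethyl)sulfonyl]oxy}hept-5-en-1-yl 2,2-dimethylpropanoate
Conditions: Tf2O, aq. Me4NOH, toluene, 0–5 °C (biphasic, no lithium or sodium ions)
Reagents that add atoms: triflic anhydride, O=S(=O)(OS(=O)(=O)C(F)(F)F)C(F)(F)F
Why: O-triflation of the non-chelated tetraalkylammonium enolate of a 1,3-dicarbonyl compound should place the sulfonyloxy group anti to the remaining carbonyl; the symmetry of the diketone removes any regiochemical question, and the (E) geometry fixes the later C9=C10 geometry.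

Step 6
Reactants: 8 methyl 4-oxothiolane-3-carboxylate; 9 allyl acetate
Product: 10 methyl (3S)-4-oxo-3-(prop-2-en-1-yl)thiolane-3-carboxylate
Conditions: [Pd(C3H5)Cl]2 (1 mol %), trans-N,N'-bis[2-(diphenylphosphino)benzoyl]cyclohexane-1,2-diamine (3 mol %; the enantiomer that gives the (3S) ester), N,N,N',N'-tetramethylguanidine, toluene, 0 °C
Reagents that add atoms: none
Why: Palladium-catalysed asymmetric allylic alkylation (Tsuji–Trost reaction) of the cyclic β-keto ester creates the quaternary stereocentre (labdane C4) by enantioface-selective attack of the prochiral enolate on the allyl complex inside the chiral ligand pocket.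

Step 7
Reactants: 10 methyl (3S)-4-oxo-3-(prop-2-en-1-yl)thiolane-3-carboxylate
Product: 11 methyl (3S)-4-hydroxy-3-(prop-2-en-1-yl)thiolane-3-carboxylate (both carbinol epimers)
Conditions: NaBH4, MeOH, −10 °C
Reagents that add atoms: none
Why: Chemoselective hydride reduction of the ketone in the presence of the ester removes the enolisable carbonyl; the new carbinol centre is destroyed again in step 9, so both epimers are carried on.

Step 8
Reactants: 11 methyl (3S)-4-hydroxy-3-(prop-2-en-1-yl)thiolane-3-carboxylate
Product: 12 methyl (3S)-4-hydroxy-3-(prop-2-en-1-yl)thiolane-3-carboxylate 1,1-dioxide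
Conditions: KHSO5 (as 2KHSO5·KHSO4·K2SO4), MeOH/H2O, 0 °C to rt
Reagents that add atoms: potassium peroxymonosulfate, [K+].[O-]S(=O)(=O)OO
Why: Oxidation of the thioether to the sulfone by peroxymonosulfate is much faster than epoxidation of the isolated terminal alkene, and no stereocentre is affected.

Step 9
Reactants: 12 methyl (3S)-4-hydroxy-3-(prop-2-en-1-yl)thiolane-3-carboxylate 1,1-dioxide
Product: 14 methyl (3S)-3-(prop-2-en-1-yl)-2,3-dihydrothiophene-3-carboxylate 1,1-dioxide, via mesylate 13 (not isolated)
Conditions: MsCl, Et3N (4 equiv), CH2Cl2, 0 °C to rt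
Reagents that add atoms: methanesulfonyl chloride, CS(=O)(=O)Cl (its atoms stay only in 13)
Why: Mesylation followed by E1cB elimination of the β-sulfonyloxy sulfone gives the cyclic vinyl sulfone; because ring C3 is quaternary, elimination can only occur towards the carbon next to sulfur.

Step 10
Reactants: 14 methyl (3S)-3-(prop-2-en-1-yl)-2,3-dihydrothiophene-3-carboxylate 1,1-dioxide; 7 (3S,5E)-5-acetyl-3-methyl-6-{[(trifluoromethyl)sulfonyl]oxy}hept-5-en-1-yl 2,2-dimethylpropanoate
Product: 16 methyl (3S)-3-[(4E,8S)-5-acetyl-4,8-dimethyl-10-(pivaloyloxy)dec-4-en-1-yl]-2,3-dihydrothiophene-3-carboxylate 1,1-dioxide, via alkylborane 15 (not isolated)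
Conditions: 9-BBN, THF, 0 °C to rt; then 7, Pd(dppf)Cl2 (5 mol %), aq. K3PO4, DMF, rt
Reagents that add atoms: 9-borabicyclo[3.3.1]nonane, B1C2CCCC1CCC2 (boron stays only in 15)
Why: Anti-Markovnikov hydroboration of the terminal alkene (the electron-poor ring alkene is left alone) and B-alkyl Suzuki–Miyaura coupling with retention at the enol triflate should give the tetrasubstituted (E)-enone with the tether cis to the side chain.

Step 11
Reactants: 16 methyl (3S)-3-[(4E,8S)-5-acetyl-4,8-dimethyl-10-(pivaloyloxy)dec-4-en-1-yl]-2,3-dihydrothiophene-3-carboxylate 1,1-dioxide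
Product: 17 methyl (3S)-3-[(4E,8S)-5-{1-[(tert-butyldimethylsilyl)oxy]ethenyl}-4,8-dimethyl-10-(pivaloyloxy)dec-4-en-1-yl]-2,3-dihydrothiophene-3-carboxylate 1,1-dioxide
Conditions: TBSOTf, Et3N, CH2Cl2, −78 to 0 °C
Reagents that add atoms: tert-butyldimethylsilyl triflate, CC(C)(C)[Si](C)(C)OS(=O)(=O)C(F)(F)F
Why: Soft enolisation of the methyl ketone at its methyl group gives the cross-conjugated 2-silyloxy-1,3-diene C7=C8(OSi)–C9=C10 without changing the C9=C10 geometry.

Step 12
Reactants: 17 methyl (3S)-3-[(4E,8S)-5-{1-[(tert-butyldimethylsilyl)oxy]ethenyl}-4,8-dimethyl-10-(pivaloyloxy)dec-4-en-1-yl]-2,3-dihydrothiophene-3-carboxylate 1,1-dioxide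
Product: 18 methyl (13S)-8-[(tert-butyldimethylsilyl)oxy]-15-(pivaloyloxy)-6β,19-sulfonyl-17-norlabd-8-en-18-oate (5α-H and 10β-methyl)
Conditions: toluene (0.01 M), BHT (cat.), propylene oxide (acid scavenger), 150 °C, sealed tube
Reagents that add atoms: none
Why: Thermal intramolecular Diels–Alder reaction of a 1,7,9-decatriene (type-1 IMDA): the 2-silyloxydiene C7=C8–C9=C10 adds suprafacially to the sulfolene double bond C5=C6 in a concerted, asynchronous [4+2] process, the closest known reactions being IMDA cyclisations of 2-silyloxydienes and of vinyl sulfone dienophiles that create angular methyl groups. Ring B is closed as the cycloadduct cyclohexene (bonds C6–C7 and C5–C10) and ring A as the six-membered ring spanned by the C1–C3 tether, both in the same event, leaving the regiodefined C8=C9 silyl enol ether. C5 is controlled by the C4 stereocentre, because the tether leaves C4 on one face of the planar sulfolene and the diene can reach only that face, which puts the ring carbon C19 axial and the ester equatorial; C6 follows from suprafacial addition to the cis ring alkene, sulfur ending cis to C4. C10 is controlled by the (E) geometry of C9=C10 (tether outside, methyl inside) together with the anti transition state (sulfolene ring exo, chair-like tether), which gives the trans ring fusion. The selectivity needed is anti over syn (trans- over cis-fused): in the syn transition state C3, held out of the sulfolene plane by the ring, is driven against the C9 side chain, so the C9 substituent acts as a steric directing group. Regiochemistry is fixed by the tether, the sulfone lowers the dienophile LUMO and the silyloxy group raises the diene HOMO, and the temperature is held below that of the 1,5-hydrogen shift of the diene.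

Step 13
Reactants: 18 methyl (13S)-8-[(tert-butyldimethylsilyl)oxy]-15-(pivaloyloxy)-6β,19-sulfonyl-17-norlabd-8-en-18-oate
Product: 19 (13S)-8-[(tert-butyldimethylsilyl)oxy]-6β,19-epithio-17-norlabd-8-ene-15,18-diol
Conditions: LiAlH4 (excess), THF, 0 °C to reflux; aqueous NaOH work-up
Reagents that add atoms: none
Why: Five-membered cyclic sulfones are the class that LiAlH4 deoxygenates readily to the sulfide, and the same hydride reduces the methyl ester to the C18 primary alcohol and cleaves the pivalate, while the silyl enol ether and all stereocentres are inert.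

Step 14
Reactants: 19 (13S)-8-[(tert-butyldimethylsilyl)oxy]-6β,19-epithio-17-norlabd-8-ene-15,18-diol
Product: 21 (13S)-15,18-dihydroxy-17-norlabdan-8-one, via desulfurised silyl enol ether 20 (not isolated)
Conditions: Raney Ni (W-2), EtOH, 60 °C; filter; then 1 M HCl, THF, rt
Reagents that add atoms: none
Why: Raney nickel hydrogenolysis of both C–S bonds (reductive desulfurisation) unveils the C19 methyl and the C6 methylene while the tetrasubstituted silyl enol ether resists hydrogenation; acid hydrolysis then gives the C8 ketone, with protonation at C9 from the α face (anti to the 10β-methyl) giving the equatorial 9β side chain, which is also the thermodynamic epimer.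

Step 15
Reactants: 21 (13S)-15,18-dihydroxy-17-norlabdan-8-one
Product: 22 (13S)-labd-8(17)-ene-15,18-diol
Conditions: Ph3PCH3Br, KOtBu (both in excess), toluene, 90 °C
Reagents that add atoms: methyltriphenylphosphonium bromide, C[P+](c1ccccc1)(c1ccccc1)c1ccccc1.[Br-] (delivers CH2 as the ylide)
Why: Wittig methylenation of the hindered C8 ketone with excess ylide, as is usual for 8-oxo-labdanes; C9 stays in its thermodynamically preferred equatorial configuration under the basic conditions.

Step 16
Reactants: 22 (13S)-labd-8(17)-ene-15,18-diol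
Product: 23 (13S)-18-hydroxylabd-8(17)-en-15-yl acetate
Conditions: Novozym 435 (immobilised Candida antarctica lipase B), vinyl acetate, MTBE, 30 °C
Reagents that add atoms: vinyl acetate, C=COC(C)=O
Why: Lipase-catalysed transesterification should acylate the unhindered C15 primary alcohol and leave the neopentyl C18 hydroxyl untouched (steric chemoselectivity).

Step 17
Reactants: 23 (13S)-18-hydroxylabd-8(17)-en-15-yl acetate
Product: 25 (13S)-15-acetoxylabd-8(17)-en-18-oic acid (target), via aldehyde 24 (not isolated)
Conditions: TEMPO (cat.), PhI(OAc)2, CH2Cl2, rt; then NaClO2, NaH2PO4, 2-methylbut-2-ene, t-BuOH/H2O, rt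
Reagents that add atoms: sodium chlorite, [Na+].[O-]Cl=O
Why: Nitroxyl-catalysed oxidation of the neopentyl alcohol to the aldehyde followed by Pinnick oxidation gives the acid; both stages tolerate the exocyclic alkene (scavenger present) and the acetate, and C4 cannot epimerise because it is quaternary.

**Compound list**

1 | (S)-citronellol, (3S)-3,7-dimethyloct-6-en-1-ol | CC(C)=CCC[C@H](C)CCO | starting material
2 | (3S)-3,7-dimethyloct-6-en-1-yl 2,2-dimethylpropanoate | CC(C)=CCC[C@H](C)CCOC(=O)C(C)(C)C | intermediate
3 | (4S)-6-[(2,2-dimethylpropanoyl)oxy]-4-methylhexanoic acid | OC(=O)CC[C@H](C)CCOC(=O)C(C)(C)C | intermediate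
4 | (3R)-5-iodo-3-methylpentyl 2,2-dimethylpropanoate | ICC[C@H](C)CCOC(=O)C(C)(C)C | intermediate
5 | pentane-2,4-dione | CC(=O)CC(C)=O | starting material
6 | (3S)-5-acetyl-3-methyl-6-oxoheptyl 2,2-dimethylpropanoate | CC(=O)C(C(C)=O)CC[C@H](C)CCOC(=O)C(C)(C)C | intermediate
7 | (3S,5E)-5-acetyl-3-methyl-6-{[(trifluoromethyl)sulfonyl]oxy}hept-5-en-1-yl 2,2-dimethylpropanoate | CC(=O)/C(CC[C@H](C)CCOC(=O)C(C)(C)C)=C(\C)OS(=O)(=O)C(F)(F)F | intermediate
8 | methyl 4-oxothiolane-3-carboxylate | COC(=O)C1CSCC1=O | starting material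
9 | allyl acetate (prop-2-en-1-yl acetate) | C=CCOC(C)=O | starting material
10 | methyl (3S)-4-oxo-3-(prop-2-en-1-yl)thiolane-3-carboxylate | COC(=O)[C@@]1(CC=C)CSCC1=O | intermediate
11 | methyl (3S)-4-hydroxy-3-(prop-2-en-1-yl)thiolane-3-carboxylate (both carbinol epimers) | COC(=O)[C@@]1(CC=C)CSCC1O | intermediate
12 | methyl (3S)-4-hydroxy-3-(prop-2-en-1-yl)thiolane-3-carboxylate 1,1-dioxide (both carbinol epimers) | COC(=O)[C@@]1(CC=C)CS(=O)(=O)CC1O | intermediate
13 | methyl (3S)-4-[(methylsulfonyl)oxy]-3-(prop-2-en-1-yl)thiolane-3-carboxylate 1,1-dioxide | COC(=O)[C@@]1(CC=C)CS(=O)(=O)CC1OS(C)(=O)=O | intermediate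
14 | methyl (3S)-3-(prop-2-en-1-yl)-2,3-dihydrothiophene-3-carboxylate 1,1-dioxide | COC(=O)[C@@]1(CC=C)CS(=O)(=O)C=C1 | intermediate
15 | methyl (3S)-3-[3-(9-borabicyclo[3.3.1]nonan-9-yl)propyl]-2,3-dihydrothiophene-3-carboxylate 1,1-dioxide | COC(=O)[C@@]1(CCCB2C3CCCC2CCC3)CS(=O)(=O)C=C1 | intermediate
16 | methyl (3S)-3-[(4E,8S)-5-acetyl-4,8-dimethyl-10-(pivaloyloxy)dec-4-en-1-yl]-2,3-dihydrothiophene-3-carboxylate 1,1-dioxide | CC(=O)/C(CC[C@H](C)CCOC(=O)C(C)(C)C)=C(\C)CCC[C@]1(C(=O)OC)CS(=O)(=O)C=C1 | intermediate
17 | methyl (3S)-3-[(4E,8S)-5-{1-[(tert-butyldimethylsilyl)oxy]ethenyl}-4,8-dimethyl-10-(pivaloyloxy)dec-4-en-1-yl]-2,3-dihydrothiophene-3-carboxylate 1,1-dioxide | C=C(O[Si](C)(C)C(C)(C)C)/C(CC[C@H](C)CCOC(=O)C(C)(C)C)=C(\C)CCC[C@]1(C(=O)OC)CS(=O)(=O)C=C1 | intermediate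
18 | methyl (13S)-8-[(tert-butyldimethylsilyl)oxy]-15-(pivaloyloxy)-6β,19-sulfonyl-17-norlabd-8-en-18-oate (trans-fused; 5α-H; 10β-methyl) | COC(=O)[C@@]12CCC[C@]3(C)C(CC[C@H](C)CCOC(=O)C(C)(C)C)=C(O[Si](C)(C)C(C)(C)C)C[C@@H](S(=O)(=O)C1)[C@@H]23 | intermediate
19 | (13S)-8-[(tert-butyldimethylsilyl)oxy]-6β,19-epithio-17-norlabd-8-ene-15,18-diol | OC[C@@]12CCC[C@]3(C)C(CC[C@H](C)CCO)=C(O[Si](C)(C)C(C)(C)C)C[C@@H](SC1)[C@@H]23 | intermediate
20 | (13S)-8-[(tert-butyldimethylsilyl)oxy]-17-norlabd-8-ene-15,18-diol | OC[C@]1(C)CCC[C@]2(C)C(CC[C@H](C)CCO)=C(O[Si](C)(C)C(C)(C)C)CC[C@@H]12 | intermediate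
21 | (13S)-15,18-dihydroxy-17-norlabdan-8-one (9α-H) | OC[C@]1(C)CCC[C@]2(C)[C@@H](CC[C@H](C)CCO)C(=O)CC[C@@H]12 | intermediate
22 | (13S)-labd-8(17)-ene-15,18-diol | C=C1CC[C@@H]2[C@](C)(CCC[C@@]2(C)CO)[C@H]1CC[C@H](C)CCO | intermediate
23 | (13S)-18-hydroxylabd-8(17)-en-15-yl acetate | C=C1CC[C@@H]2[C@](C)(CCC[C@@]2(C)CO)[C@H]1CC[C@H](C)CCOC(C)=O | intermediate
24 | (13S)-18-oxolabd-8(17)-en-15-yl acetate | C=C1CC[C@@H]2[C@](C)(CCC[C@@]2(C)C=O)[C@H]1CC[C@H](C)CCOC(C)=O | intermediate
25 | (13S)-15-acetoxylabd-8(17)-en-18-oic acid; (1R,4aR,5S,8aR)-5-[(3S)-5-acetoxy-3-methylpentyl]-1,4a-dimethyl-6-methylidenedecahydronaphthalene-1-carboxylic acid | C=C1CC[C@@H]2[C@](C)(CCC[C@@]2(C)C(=O)O)[C@H]1CC[C@H](C)CCOC(C)=O | target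

**Step count and risks**

Total step count: 17. Longest linear sequence: 13 steps (steps 1–5 and 10–17, from (S)-citronellol).

Steps most likely to fail:

Step 12 (key cycloaddition). The C5–C10 bond joins two congested centres and the tether forces the less favoured orbital pairing. The cycloaddition may therefore be too slow below the temperature at which the diene undergoes a 1,5-hydrogen shift or loses its silyl group, or the anti/syn preference may erode. The fallback sets out from enone 16 and returns at 18. Enone 16 is deprotonated at its methyl group with LiHMDS (THF, −78 °C) to the cross-conjugated lithium dienolate F1. A metal dienolate is a far more electron-rich 2-oxydiene than its silyl ether, and on warming towards 0 °C the anion-accelerated intramolecular [4+2] annulation (the known tandem-Michael-type annulation of enone dienolates with vinyl sulfones and acrylates) should give the lithium enolate of the tricyclic ketone F2 at a temperature where no hydrogen shift occurs. O-silylation of F2 with TBSCl/HMPA at −78 °C returns to 18.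

Step 5 (enol triflate geometry). Partial chelation or E/Z equilibration of the vinylogous acyl triflate would erode the geometry, and the (Z) isomer would lead to a cis-fused decalin in step 12. The fallback sets out from diketone 6 and returns at 16. Diketone 6 is sulfonylated with TsCl, N-methylimidazole and Et3N in MeCN, a kinetically controlled O-sulfonylation through the N-sulfonylimidazolium ion of the amine-generated, cation-free enolate that is known to favour the (E) isomer for 2-substituted 1,3-dicarbonyl compounds. This gives the (E)-enol tosylate (3S,5E)-5-acetyl-3-methyl-6-(tosyloxy)hept-5-en-1-yl pivalate F3, a configurationally more robust electrophile. F3 is then coupled with alkylborane 15 using Pd(OAc)2, dicyclohexyl(2',6'-dimethoxybiphenyl-2-yl)phosphine and K3PO4 to give 16.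

Step 10 (fragment coupling). Transmetalation of the B-alkyl ate complex to the hindered, tetrasubstituted vinylpalladium species may be slow, with hydroxide addition–elimination at the β-triflyloxy enone and protodeboronation competing. The fallback sets out from 14 and returns at 16 by changing the organometal from boron to zinc. Alkylborane 15 (from 14 and 9-BBN) is oxidised under neutral conditions with Me3NO to the primary alcohol methyl (3S)-3-(3-hydroxypropyl)-2,3-dihydrothiophene-3-carboxylate 1,1-dioxide F4. Treatment with I2, PPh3 and imidazole gives the iodide methyl (3S)-3-(3-iodopropyl)-2,3-dihydrothiophene-3-carboxylate 1,1-dioxide F5, and zinc dust with LiCl in THF converts it into the alkylzinc iodide F6. Base-free Negishi coupling of F6 with triflate 7 (Pd(OAc)2, dicyclohexyl(2',6'-dimethoxybiphenyl-2-yl)phosphine, THF, rt) gives 16.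

**Further compounds**

F1 | step 12 | lithium cross-conjugated dienolate of enone 16 | [Li+].C=C([O-])/C(CC[C@H](C)CCOC(=O)C(C)(C)C)=C(\C)CCC[C@]1(C(=O)OC)CS(=O)(=O)C=C1
F2 | step 12 | lithium enolate (C8–O, C8=C9) of methyl (13S)-8-oxo-15-(pivaloyloxy)-6β,19-sulfonyl-17-norlabdan-18-oate | [Li+].COC(=O)[C@@]12CCC[C@]3(C)C(CC[C@H](C)CCOC(=O)C(C)(C)C)=C([O-])C[C@@H](S(=O)(=O)C1)[C@@H]23
F3 | step 5 | (3S,5E)-5-acetyl-3-methyl-6-{[(4-methylphenyl)sulfonyl]oxy}hept-5-en-1-yl 2,2-dimethylpropanoate | CC(=O)/C(CC[C@H](C)CCOC(=O)C(C)(C)C)=C(\C)OS(=O)(=O)c1ccc(C)cc1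
F4 | step 10 | methyl (3S)-3-(3-hydroxypropyl)-2,3-dihydrothiophene-3-carboxylate 1,1-dioxide | COC(=O)[C@@]1(CCCO)CS(=O)(=O)C=C1
F5 | step 10 | methyl (3S)-3-(3-iodopropyl)-2,3-dihydrothiophene-3-carboxylate 1,1-dioxide | COC(=O)[C@@]1(CCCI)CS(=O)(=O)C=C1
F6 | step 10 | {3-[(3S)-3-(methoxycarbonyl)-1,1-dioxo-2,3-dihydrothiophen-3-yl]propyl}zinc iodide | COC(=O)[C@@]1(CCC[Zn]I)CS(=O)(=O)C=C1
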